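## Structural features

The target is a diaryl ether of two benzene rings with no other ring. Ring A is a benzoic acid (C1 CO2H) with a methoxy group at C2, an (S)-1-hydroxy-3-methylbutyl chain at C3 and the ether oxygen at C6. Ring B is attached through C1' and carries a phenol at C2', a methyl group at C4' and a hydroxymethyl group at C6'.

The ether oxygen has an ortho substituent on every side (CO2H on ring A, OH and CH2OH on ring B), and ring A has four contiguous substituents (C6, C1, C2, C3). A late aryl–O coupling and a stepwise substitution of ring A are therefore both unattractive, and this is the real difficulty.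

The only stereocentre is the benzylic carbinol carbon on C3. It has no neighbouring stereocentre, so it must be set absolutely; CIP analysis of the SMILES gives S.

This carbinol is ortho to the C2 methoxy group and para to the C6 aryloxy group, so it ionises easily in acid (racemisation, elimination) and is exposed to hydrogenolysis. The ring B hydroxymethyl group is a second benzylic alcohol, and the ring B phenol is an oxidisable catechol mono-ether.

The carboxyl group lies between two ortho substituents, so an ester at C1 resists saponification. Under activating conditions the acid could also close an eight-membered lactone onto the ring B CH2OH.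

The key step uses the oxygen pattern of ring A. C2 (oxygen), C1 (carboxyl) and C6 (aryloxy) in a row, with carbon at C3, is what a 1,1-dioxygenated 2-substituted butadiene (C2–C5) gives when it adds to a 3-aryloxypropiolate (C6, C1) and the adduct aromatises.

## Logic of the disconnections

**29 to 28 to 27.** The two O–Si bonds are cut first, then the two O–CH2Ph bonds (phenol ether and carboxyl ester). All four hydroxyl-type groups are masked until the end, and the acid is released without saponifying a di-ortho-substituted ester. The forward demand is that hydrogenolysis spares the two benzylic C–O bonds; it is therefore run on 27, where both are still bulky silyl ethers, and fluoride comes last.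

**27 to 26.** The O–CH3 bond at C2 is cut. This leaves a salicylate, the direct outcome of the ring-forming step. The forward step must alkylate a hydrogen-bonded, flanked phenol without touching the alkyl silyl ethers or the benzyl ester.

**26 to 10 and 23.** The C1–C2 and C5–C6 bonds of ring A are cut. The tetrasubstituted arene falls into a four-carbon diene that carries the stereocentre and a two-carbon alkyne that already carries the aryl–O bond and the carboxyl carbon. The forward step must give one regiochemistry and must aromatise without harming the benzylic silyl ether.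

**23 to 19 and 20, and 19 to 17 and 18.** The bond between the alkyne and the carboxyl carbon is cut, then the bond between the ring B oxygen and the two-carbon unit. The hindered aryl–O bond is thus made on a small, linear electrophile, where the two ortho groups of ring B count for little. The forward steps need a phenol with both other oxygens masked by groups that withstand carbonate at 70 °C and n-BuLi at −78 °C.

**17 to 16 to 15 to 13 to 12 to 11.** Cut in turn: the O–Si bond of the primary alcohol, the C–H bond of the hydroxymethyl carbon (back to the aldehyde), the O–benzyl bond, the O–methyl bond (exchange of the phenol mask) and the aryl–CHO bond. This leads back to a cheap phenol that already has the methyl group and both oxygens in place. The forward demands are ortho-selective formylation and differentiation of two phenols by their relation to the formyl group.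

**10 to 8 to 7 to 6.** The enol O–Si bond, the carbinol O–Si bond and the ester C–O bond (back to the imide) are cut. The diene becomes an ordinary aldol adduct. The forward demand is enolate formation without loss of the β-silyloxy group; the configuration at C2 of 6 to 8 is irrelevant because that carbon becomes sp2.

**6 to 3 and 4, and 3 to 1 and 2.** The bond between the future C3 of ring A and the carbinol carbon is cut (aldol), then the N–acyl bond. The stereocentre is set by a recoverable auxiliary, and three commercial materials remain. The forward demand is α-selective (not γ-selective) reaction of the dienolate with the correct facial sense.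

## Other disconnections considered

**Alternative 1:** The aryl–O bond at C6 and the C1–carboxyl bond are cut, which turns ring A into an aryne spanning C1 and C6.

- Forward step: CsF would release the 3-methoxyaryne from the ortho-silylaryl triflate A2. The phenoxide of 17 would add at C6, and the C1 aryl anion would be trapped by carbon dioxide A3 to give acid A1.
- In its favour: both bonds around the crowded ether form in one convergent operation on an sp-hybridised electrophile that is insensitive to ortho substituents. The regiochemistry is plausible, because the inductive effect of the C2 methoxy group distorts the aryne so that the nucleophile attacks the distal carbon (C6) and charge develops at C1 next to oxygen.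
- Better than the chosen plan on one point: A1 already has the free acid and the C2 methyl ether, so no methylation and no unmasking of a carboxyl derivative follow the key step.
- Against it: an aryl anion generated by an oxygen nucleophile is readily protonated, so the diaryl ether lacking the carboxyl group is the expected competitor. Carbon dioxide also ties up the phenoxide reversibly as a carbonate. Aryne couplings that end in carboxylation are developed mainly for nitrogen nucleophiles.
- Structure: the problem of ring A is moved, not solved. A2 is itself a 1,2,3,4-tetrasubstituted arene with the stereocentre on it and needs its own multistep synthesis. The chosen plan draws all four contiguous substituents from two acyclic pieces.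
- Mechanism and step economy: both plans fix regiochemistry by polarity and are equal there. The steps saved after the key step would probably be spent on A2.

**Alternative 2:** Ring B is disconnected instead, at the C4'–C5' and C1'–C6' bonds. This leaves ring A as the aryloxymethyl ynone A5 and the three-carbon ketone 1,1-dimethoxyacetone A6.

- Forward step: the lithium enolate of A6, formed at its methyl group, would add to the ynone of A5 (C4'–C5'). The carbanion between the ether oxygen and the ketone would close on the new ketone (C1'–C6'). Loss of water and tautomerisation would give phenol A4 with C6' as a dimethyl acetal.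
- In its favour: the ring B oxygen is never attached to an aromatic carbon by arylation. This is the equal of the chosen plan, which also avoids a hindered arylation.
- Better than the chosen plan on one point: the ring B phenol emerges unprotected, so no benzyl group is needed.
- Against it: the ArO–CH2–C(=O) protons of A5 are the most acidic in the mixture, so proton transfer and self-condensation compete with conjugate addition. Only the (Z)-enone from the Michael addition can cyclise. Enolisation towards the acetal carbon opens a second six-membered aldol mode. The free acid of A5 consumes base.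
- Structure: the plan builds the simpler ring and presupposes the harder one. A5 needs a finished ring A with its four contiguous substituents and the stereocentre, which is exactly what the chosen key step provides.
- Step economy: the acetal of A4 needs hydrolysis and reduction next to an acid-sensitive benzylic silyl ether. With ring A counted, the route is unlikely to be shorter.

**Alternative 3:** Ring A is again made by a two-bond cut, but at C1–C2 and C3–C4. C1, C6, C5 and C4 come from the 4-aryloxy-3-carbomethoxy-2-pyrone A8, and C2 and C3 from the (S)-silyloxy methyl ynol ether A9.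

- Forward step: heating A8 with A9 would give a bridged lactone by [4+2] addition, which extrudes CO2 to give arene A7 directly.
- In its favour: the ring is assembled with the aryl–O bond already made (addition–elimination of the phenoxide of 17 at C4 of a pyrone), which equals the chosen plan. The polarity (nucleophilic β-carbon of the ynol ether to C6 of the pyrone) gives the required orientation.
- Better than the chosen plan on two points: C2 arrives as the methyl ether, so the methylation step disappears, and aromatisation needs no elimination.
- Against it: the aryloxy group at C4 is a donor on a diene that must act as the electron-poor partner. The inverse-demand addition would need temperatures at which a propargylic-oxygenated ynol ether tends to decompose.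
- Structure: a 5,6-unsubstituted 4-hydroxy-2-pyrone-3-carboxylate, needed for A8, is not a common building block. A9 needs an asymmetric alkynylation or ynone reduction no shorter than the aldol route to 10. The methyl ester of A7 sits between two ortho substituents; the chosen plan avoids this weak point with a benzyl ester, which A8 could equally carry.
- Mechanism and step economy: both are polarity-controlled. Alternative 3 has one step fewer after the key step but more, and less certain, steps before it.

Key step: step 13

Remarks on the chemistry:

- Assumption: the ketene acetal 10 forms as a mixture of double-bond isomers and the C2 configuration of 6 to 8 may erode; both are immaterial because that carbon becomes aromatic C3.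
- Structure check: no error was found. The stereocentre is S and the (R)-auxiliary is the one that delivers it.
- Design changes within the same disconnection: (a) the alkyne carries a benzyl ester, not a methyl ester, so the carboxyl group is freed by hydrogenolysis rather than by saponification of a di-ortho-substituted benzoate; (b) the side-chain alcohol carries a tert-butyldimethylsilyl group, which goes on a hindered secondary alcohol more easily and crowds the diene less.
- Abbreviation: ArB = 2-(benzyloxy)-4-methyl-6-[(triisopropylsilyloxy)methyl]phenyl.

## Route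

Step 1
Reactants: 1 (R)-4-benzyl-2-oxazolidinone; 2 (E)-but-2-enoyl chloride (crotonyl chloride)
Product: 3 (4R)-4-benzyl-3-[(2E)-but-2-enoyl]-1,3-oxazolidin-2-one
Conditions: n-BuLi, THF, −78 °C; then 2, −78 → 0 °C
Reagents that add atoms: none
Why: N-acylation of the lithiated oxazolidinone by an acid chloride is standard imide formation, and the (E)-alkene is untouched at low temperature.

Step 2
Reactants: 3 (4R)-4-benzyl-3-[(2E)-but-2-enoyl]-1,3-oxazolidin-2-one; 4 3-methylbutanal (isovaleraldehyde)
Product: 6 (4R)-4-benzyl-3-[(2R,3S)-2-ethenyl-3-hydroxy-5-methylhexanoyl]-1,3-oxazolidin-2-one, via dibutylboron (Z)-dienolate 5 (not isolated)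
Conditions: Bu2BOTf, Et3N, CH2Cl2, −78 → 0 °C; 4, −78 → 0 °C; pH 7 buffer, MeOH, H2O2, 0 °C
Reagents that add atoms: none
Why: Evans syn aldol: γ-deprotonation gives the (Z)-boron dienolate 5, which reacts at its α-carbon through a chair Zimmerman–Traxler transition state. The benzyl group of the (R)-auxiliary shields one enolate face, so the carbinol carbon should form as S (and C2 as R, erased later).

Step 3
Reactants: 6 (4R)-4-benzyl-3-[(2R,3S)-2-ethenyl-3-hydroxy-5-methylhexanoyl]-1,3-oxazolidin-2-one
Product: 7 methyl (2R,3S)-2-ethenyl-3-hydroxy-5-methylhexanoate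
Conditions: MeMgBr, MeOH, 0 °C; aq. NH4Cl
Reagents that add atoms: methanol (as MeOMgBr), CO
Why: Magnesium methoxide transesterification cleaves the exocyclic acyl–N bond of a β-hydroxy imide under weakly basic conditions that disfavour retro-aldol, and the auxiliary is recovered. Epimerisation at C2 or alkene migration would be harmless, because the same dienolate results in step 5.

Step 4
Reactants: 7 methyl (2R,3S)-2-ethenyl-3-hydroxy-5-methylhexanoate
Product: 8 methyl (2R,3S)-3-(tert-butyldimethylsilyloxy)-2-ethenyl-5-methylhexanoate
Conditions: tBuMe2SiOTf, 2,6-lutidine, CH2Cl2, −78 → 0 °C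
Reagents that add atoms: tert-butyldimethylsilyl triflate, CC(C)(C)[Si](C)(C)OS(=O)(=O)C(F)(F)F
Why: Silyl triflate with a hindered pyridine base silylates hindered secondary alcohols reliably. The ether is stable to amide bases and to the thermal key step, and is removed by fluoride at the end.

Step 5
Reactants: 8 methyl (2R,3S)-3-(tert-butyldimethylsilyloxy)-2-ethenyl-5-methylhexanoate
Product: 10 (S)-2-[1-(tert-butyldimethylsilyloxy)-3-methylbutyl]-1-methoxy-1-(trimethylsilyloxy)buta-1,3-diene (mixture of ketene acetal isomers), via lithium dienolate 9 (not isolated)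
Conditions: LiN(iPr)2, THF, −78 °C; Me3SiCl, −78 °C → rt; pentane, filtration under argon, used crude
Reagents that add atoms: chlorotrimethylsilane, C[Si](C)(C)Cl
Why: The C2 proton is both α to the ester and allylic, so deprotonation at −78 °C gives dienolate 9, and O-silylation gives the vinylketene acetal (silyl ketene acetal formation). At this temperature E1cB loss of the β-silyloxide should be slow, and the carbinol carbon carries no acidic hydrogen, so its configuration is kept.

Step 6
Reactants: 11 creosol (2-methoxy-4-methylphenol)
Product: 12 2-hydroxy-3-methoxy-5-methylbenzaldehyde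
Conditions: MgCl2, Et3N, (CH2O)n, MeCN, reflux; 1 M HCl
Reagents that add atoms: paraformaldehyde (formaldehyde), C=O
Why: Magnesium-mediated ortho-formylation of phenols is ortho-specific, and the only free ortho position of 11 is C6. A second equivalent of formaldehyde takes up the hydride.

Step 7
Reactants: 12 2-hydroxy-3-methoxy-5-methylbenzaldehyde
Product: 13 2,3-dihydroxy-5-methylbenzaldehyde
Conditions: BBr3, CH2Cl2, −78 → 0 °C; H2O
Reagents that add atoms: none
Why: Lewis-acid cleavage of the aryl methyl ether (bromide attacks the methyl group of the boron-complexed ether) frees the second phenol, so that a removable group can take the place of methyl. The formyl group returns on aqueous work-up.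

Step 8
Reactants: 13 2,3-dihydroxy-5-methylbenzaldehyde
Product: 15 3-(benzyloxy)-2-hydroxy-5-methylbenzaldehyde, via disodium catecholate 14 (not isolated)
Conditions: NaH (2.2 equiv), THF–DMSO, 0 °C → rt; BnBr (1.0 equiv); 1 M HCl
Reagents that add atoms: benzyl bromide, BrCc1ccccc1
Why: Williamson etherification of the dianion: the 2-phenoxide of 14 is conjugated with and chelated to the formyl group, so one equivalent of benzyl bromide should react at the more basic 3-phenoxide.

Step 9
Reactants: 15 3-(benzyloxy)-2-hydroxy-5-methylbenzaldehyde
Product: 16 2-(benzyloxy)-6-(hydroxymethyl)-4-methylphenol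
Conditions: NaBH4, MeOH–THF, 0 °C
Reagents that add atoms: none
Why: Borohydride reduction of an aromatic aldehyde; nothing else in 15 is reducible under these conditions.

Step 10
Reactants: 16 2-(benzyloxy)-6-(hydroxymethyl)-4-methylphenol
Product: 17 2-(benzyloxy)-4-methyl-6-[(triisopropylsilyloxy)methyl]phenol
Conditions: iPr3SiCl, imidazole, CH2Cl2, 0 °C → rt
Reagents that add atoms: chlorotriisopropylsilane, CC(C)[Si](Cl)(C(C)C)C(C)C
Why: Chemoselective silylation: the primary benzylic alcohol reacts with the bulky silyl chloride much faster than the phenol, which is flanked by two ortho substituents.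

Step 11
Reactants: 17 2-(benzyloxy)-4-methyl-6-[(triisopropylsilyloxy)methyl]phenol; 18 trichloroethylene
Product: 19 1-(benzyloxy)-2-[(E)-1,2-dichloroethenyloxy]-5-methyl-3-[(triisopropylsilyloxy)methyl]benzene
Conditions: K2CO3, DMF, 70 °C
Reagents that add atoms: none
Why: Carbonate converts 18 into dichloroacetylene in the flask, and anti addition of the phenoxide to this linear electrophile gives the (E)-dichlorovinyl ether (vinylic substitution by elimination–addition). Attack on an sp carbon is little affected by the two ortho groups of ring B.

Step 12
Reactants: 19 1-(benzyloxy)-2-[(E)-1,2-dichloroethenyloxy]-5-methyl-3-[(triisopropylsilyloxy)methyl]benzene; 20 benzyl chloroformate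
Product: 23 benzyl 3-{2-(benzyloxy)-4-methyl-6-[(triisopropylsilyloxy)methyl]phenoxy}prop-2-ynoate, via chloroethynyl aryl ether 21 (not isolated), via lithium aryloxyacetylide 22 (not isolated)
Conditions: n-BuLi (2.3 equiv), THF, −78 → −40 °C; cannulation into 20 (2 equiv), THF, −78 °C
Reagents that add atoms: none
Why: Deprotonation and β-elimination give 21, lithium–chlorine exchange with the second equivalent of n-BuLi gives acetylide 22, and C-acylation by the chloroformate gives the ynoate. This is the dichlorovinyl ether route to ynol ether acetylides, and inverse addition keeps the electrophile in excess to suppress a second addition.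

Step 13
Reactants: 10 (S)-2-[1-(tert-butyldimethylsilyloxy)-3-methylbutyl]-1-methoxy-1-(trimethylsilyloxy)buta-1,3-diene; 23 benzyl 3-{2-(benzyloxy)-4-methyl-6-[(triisopropylsilyloxy)methyl]phenoxy}prop-2-ynoate
Product: 26 benzyl 6-(ArB-oxy)-3-[(1S)-1-(tert-butyldimethylsilyloxy)-3-methylbutyl]-2-hydroxybenzoate, via cyclohexa-1,4-diene cycloadduct 24 (not isolated), via aryl trimethylsilyl ether 25 (not isolated)
Conditions: 10 (2 equiv), toluene, 100–110 °C, sealed tube; then 10% aq. citric acid–THF, rt
Reagents that add atoms: none
Why: The dienyl ketene acetal 10 is a very electron-rich diene with its largest HOMO coefficient on the unsubstituted terminus (C5), and the ynoate 23 remains electrophilic at its β-carbon (C6) despite the aryloxy donor, so a strongly asynchronous normal-demand [4+2] cycloaddition is expected in which the C5–C6 bond leads and the C1–C2 bond follows. Ring A is thus closed by an intermolecular [4+2] addition; in the stepwise limit the second bond forms by 6-exo-trig attack of the allenoate carbon C1 on the methoxy(silyloxy)carbenium carbon C2. Cyclohexa-1,4-diene 24 then loses methanol by 1,4-elimination (C2–OMe and the doubly allylic C5–H), driven by aromatisation, and the aryl silyl ether 25 is hydrolysed on acidic work-up to the hydrogen-bonded salicylate 26. The closest known reaction type is the Diels–Alder/aromatisation of 1-alkoxy-1-silyloxybuta-1,3-dienes with alkynoates to give salicylates. No stereocentre is formed; the (S)-carbinol carbon is a spectator that is neither enolisable nor ionised under neutral thermal conditions. The selectivity required is regiochemical and is secured by the polarity match just described, which places the aryloxy group on C6 and the oxygenated carbon C2 next to the ester. If part of 24 loses trimethylsilanol instead of methanol, the product is 27, the product of step 14, so both elimination channels converge. The C3 substituent biases the diene towards the s-cis conformer, the tert-butyldimethylsilyl group crowds C2 less than a triisopropylsilyl group would, and the excess of 10 compensates for the lower dienophilicity of the push–pull alkyne.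

Step 14
Reactants: 26 benzyl 6-(ArB-oxy)-3-[(1S)-1-(tert-butyldimethylsilyloxy)-3-methylbutyl]-2-hydroxybenzoate
Product: 27 benzyl 6-(ArB-oxy)-3-[(1S)-1-(tert-butyldimethylsilyloxy)-3-methylbutyl]-2-methoxybenzoate
Conditions: MeI, K2CO3, DMF, rt → 40 °C
Reagents that add atoms: iodomethane, CI
Why: Williamson O-methylation of the salicylate phenol; the alkyl silyl ethers and the benzyl ester are inert to carbonate in DMF. Silyl migration from the alkyl oxygen to the phenoxide is thermodynamically disfavoured, so the carbinol stays protected.

Step 15
Reactants: 27 benzyl 6-(ArB-oxy)-3-[(1S)-1-(tert-butyldimethylsilyloxy)-3-methylbutyl]-2-methoxybenzoate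
Product: 28 3-[(1S)-1-(tert-butyldimethylsilyloxy)-3-methylbutyl]-6-{2-hydroxy-4-methyl-6-[(triisopropylsilyloxy)methyl]phenoxy}-2-methoxybenzoic acid
Conditions: H2 (1 atm), 10% Pd/C, EtOAc, rt
Reagents that add atoms: none
Why: Catalytic hydrogenolysis cleaves the aryl benzyl ether and the benzyl ester in one neutral operation, so the di-ortho-substituted carboxyl group is freed without saponification. Both benzylic C–O bonds of the skeleton are still bulky silyl ethers in this step, which should protect them from hydrogenolysis.

Step 16
Reactants: 28 3-[(1S)-1-(tert-butyldimethylsilyloxy)-3-methylbutyl]-6-{2-hydroxy-4-methyl-6-[(triisopropylsilyloxy)methyl]phenoxy}-2-methoxybenzoic acid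
Product: 29 6-[2-hydroxy-6-(hydroxymethyl)-4-methylphenoxy]-3-[(1S)-1-hydroxy-3-methylbutyl]-2-methoxybenzoic acid (target)
Conditions: Bu4NF (6 equiv), THF, 0 °C → rt; cold 0.5 M HCl to pH 3–4
Reagents that add atoms: none
Why: Fluoride-mediated desilylation removes both silyl ethers under basic conditions. These conditions neither ionise the electron-rich benzylic carbinol nor activate the acid towards lactonisation, so the S centre set in step 2 is kept.

## Compound list

1 | (R)-4-benzyl-2-oxazolidinone | O=C1N[C@H](Cc2ccccc2)CO1 | starting material
2 | (E)-but-2-enoyl chloride (crotonyl chloride) | C/C=C/C(=O)Cl | starting material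
3 | (4R)-4-benzyl-3-[(2E)-but-2-enoyl]-1,3-oxazolidin-2-one | C/C=C/C(=O)N1[C@H](Cc2ccccc2)COC1=O | intermediate
4 | 3-methylbutanal (isovaleraldehyde) | CC(C)CC=O | starting material
5 | (4R)-4-benzyl-3-[(1Z)-1-(dibutylboryloxy)buta-1,3-dienyl]-1,3-oxazolidin-2-one (boron dienolate, not isolated) | C=C/C=C(\OB(CCCC)CCCC)N1[C@H](Cc2ccccc2)COC1=O | intermediate
6 | (4R)-4-benzyl-3-[(2R,3S)-2-ethenyl-3-hydroxy-5-methylhexanoyl]-1,3-oxazolidin-2-one | C=C[C@H]([C@@H](O)CC(C)C)C(=O)N1[C@H](Cc2ccccc2)COC1=O | intermediate
7 | methyl (2R,3S)-2-ethenyl-3-hydroxy-5-methylhexanoate | C=C[C@H]([C@@H](O)CC(C)C)C(=O)OC | intermediate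
8 | methyl (2R,3S)-3-(tert-butyldimethylsilyloxy)-2-ethenyl-5-methylhexanoate | C=C[C@H]([C@@H](O[Si](C)(C)C(C)(C)C)CC(C)C)C(=O)OC | intermediate
9 | lithium dienolate of 8 (not isolated) | C=CC(=C(OC)O[Li])[C@@H](O[Si](C)(C)C(C)(C)C)CC(C)C | intermediate
10 | (S)-2-[1-(tert-butyldimethylsilyloxy)-3-methylbutyl]-1-methoxy-1-(trimethylsilyloxy)buta-1,3-diene (ketene acetal geometry not defined) | C=CC(=C(OC)O[Si](C)(C)C)[C@@H](O[Si](C)(C)C(C)(C)C)CC(C)C | intermediate
11 | creosol (2-methoxy-4-methylphenol) | Cc1ccc(O)c(OC)c1 | starting material
12 | 2-hydroxy-3-methoxy-5-methylbenzaldehyde | Cc1cc(C=O)c(O)c(OC)c1 | intermediate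
13 | 2,3-dihydroxy-5-methylbenzaldehyde | Cc1cc(C=O)c(O)c(O)c1 | intermediate
14 | disodium 3-formyl-5-methylbenzene-1,2-diolate (not isolated) | Cc1cc(C=O)c([O-])c([O-])c1.[Na+].[Na+] | intermediate
15 | 3-(benzyloxy)-2-hydroxy-5-methylbenzaldehyde | Cc1cc(C=O)c(O)c(OCc2ccccc2)c1 | intermediate
16 | 2-(benzyloxy)-6-(hydroxymethyl)-4-methylphenol | Cc1cc(CO)c(O)c(OCc2ccccc2)c1 | intermediate
17 | 2-(benzyloxy)-4-methyl-6-[(triisopropylsilyloxy)methyl]phenol | Cc1cc(CO[Si](C(C)C)(C(C)C)C(C)C)c(O)c(OCc2ccccc2)c1 | intermediate
18 | trichloroethylene | ClC=C(Cl)Cl | starting material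
19 | 1-(benzyloxy)-2-[(E)-1,2-dichloroethenyloxy]-5-methyl-3-[(triisopropylsilyloxy)methyl]benzene | Cl/C=C(/Cl)Oc1c(OCc2ccccc2)cc(C)cc1CO[Si](C(C)C)(C(C)C)C(C)C | intermediate
20 | benzyl chloroformate | O=C(Cl)OCc1ccccc1 | starting material
21 | 1-(benzyloxy)-2-(chloroethynyloxy)-5-methyl-3-[(triisopropylsilyloxy)methyl]benzene (not isolated) | ClC#COc1c(OCc2ccccc2)cc(C)cc1CO[Si](C(C)C)(C(C)C)C(C)C | intermediate
22 | lithium 2-(ArB-oxy)acetylide (not isolated) | [Li]C#COc1c(OCc2ccccc2)cc(C)cc1CO[Si](C(C)C)(C(C)C)C(C)C | intermediate
23 | benzyl 3-{2-(benzyloxy)-4-methyl-6-[(triisopropylsilyloxy)methyl]phenoxy}prop-2-ynoate | O=C(OCc1ccccc1)C#COc1c(OCc2ccccc2)cc(C)cc1CO[Si](C(C)C)(C(C)C)C(C)C | intermediate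
24 | benzyl 2-(ArB-oxy)-5-[(1S)-1-(tert-butyldimethylsilyloxy)-3-methylbutyl]-6-methoxy-6-(trimethylsilyloxy)cyclohexa-1,4-diene-1-carboxylate (not isolated; C6 of the cyclohexadiene not defined) | COC1(O[Si](C)(C)C)C(C(=O)OCc2ccccc2)=C(Oc2c(OCc3ccccc3)cc(C)cc2CO[Si](C(C)C)(C(C)C)C(C)C)CC=C1[C@@H](O[Si](C)(C)C(C)(C)C)CC(C)C | intermediate
25 | benzyl 6-(ArB-oxy)-3-[(1S)-1-(tert-butyldimethylsilyloxy)-3-methylbutyl]-2-(trimethylsilyloxy)benzoate (not isolated) | C[Si](C)(C)Oc1c([C@@H](O[Si](C)(C)C(C)(C)C)CC(C)C)ccc(Oc2c(OCc3ccccc3)cc(C)cc2CO[Si](C(C)C)(C(C)C)C(C)C)c1C(=O)OCc1ccccc1 | intermediate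
26 | benzyl 6-{2-(benzyloxy)-4-methyl-6-[(triisopropylsilyloxy)methyl]phenoxy}-3-[(1S)-1-(tert-butyldimethylsilyloxy)-3-methylbutyl]-2-hydroxybenzoate | Oc1c([C@@H](O[Si](C)(C)C(C)(C)C)CC(C)C)ccc(Oc2c(OCc3ccccc3)cc(C)cc2CO[Si](C(C)C)(C(C)C)C(C)C)c1C(=O)OCc1ccccc1 | intermediate
27 | benzyl 6-{2-(benzyloxy)-4-methyl-6-[(triisopropylsilyloxy)methyl]phenoxy}-3-[(1S)-1-(tert-butyldimethylsilyloxy)-3-methylbutyl]-2-methoxybenzoate | COc1c([C@@H](O[Si](C)(C)C(C)(C)C)CC(C)C)ccc(Oc2c(OCc3ccccc3)cc(C)cc2CO[Si](C(C)C)(C(C)C)C(C)C)c1C(=O)OCc1ccccc1 | intermediate
28 | 3-[(1S)-1-(tert-butyldimethylsilyloxy)-3-methylbutyl]-6-{2-hydroxy-4-methyl-6-[(triisopropylsilyloxy)methyl]phenoxy}-2-methoxybenzoic acid | COc1c([C@@H](O[Si](C)(C)C(C)(C)C)CC(C)C)ccc(Oc2c(O)cc(C)cc2CO[Si](C(C)C)(C(C)C)C(C)C)c1C(=O)O | intermediate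
29 | 6-[2-hydroxy-6-(hydroxymethyl)-4-methylphenoxy]-3-[(1S)-1-hydroxy-3-methylbutyl]-2-methoxybenzoic acid | COc1c([C@@H](O)CC(C)C)ccc(Oc2c(O)cc(C)cc2CO)c1C(=O)O | target

## Step count and least certain steps

Total step count: 16 (steps 1–5 give the diene, steps 6–12 the alkyne, steps 13–16 join them and finish).
Longest linear sequence: 11 steps, from 11 through steps 6–12 and 13–16 to 29.

**Step 13 (key step).** The cycloaddition is most likely to be too slow, because the aryloxy donor raises the LUMO of the ynoate. Hydrolysis or oligomerisation of the ketene acetal, [2+2] addition at its electron-rich double bond, or arrest at an open-chain vinylogous Michael adduct could then outrun ring closure.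

Fallback, setting out from 10 and 17 and returning at 27: the aryl–O bond is moved to after ring formation. Commercial benzyl propiolate is brominated (N-bromosuccinimide, AgNO3 cat., acetone) to benzyl 3-bromopropiolate F1, a strongly activated dienophile of the same polarity. Heating F1 with 10 in toluene, followed by the same mild acid work-up, should give benzyl 6-bromo-3-[(1S)-1-(tert-butyldimethylsilyloxy)-3-methylbutyl]-2-hydroxybenzoate F2. Methylation (MeI, K2CO3, DMF) gives benzyl 6-bromo-3-[(1S)-1-(tert-butyldimethylsilyloxy)-3-methylbutyl]-2-methoxybenzoate F3. Ullmann etherification of F3 with 17 (CuI, picolinic acid, K3PO4, DMSO, 90 °C), helped by the ortho ester, gives 27. The ring-forming logic is kept, but the hindered arylation that the main route avoids has to be accepted.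

**Step 12.** Generation and acylation of the aryloxyacetylide may fail through decomposition of the labile ynol ether anion above −40 °C, competing lithiation at the two benzylic O–CH2 positions, or a second addition of the acetylide to the product ynoate.

Fallback, setting out from 17 (it also replaces step 11) and returning at 23: oxa-Michael addition of 17 to benzyl propiolate (DABCO cat., CH2Cl2, rt) gives benzyl (E)-3-(ArB-oxy)prop-2-enoate F4. Bromine addition at low temperature followed by Et3N gives benzyl (Z)-2-bromo-3-(ArB-oxy)prop-2-enoate F5, in which bromine is anti to the β-hydrogen. Anti elimination with KN(SiMe3)2 (THF, −78 °C) then gives 23. Neither dichloroacetylene nor an alkyllithium is needed. The electron-rich ring B must be spared in the bromination, for instance with pyridinium tribromide.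

**Step 5.** The ester dienolate may lose the β-silyloxide by E1cB elimination before it is silylated, and the trimethylsilyl ketene acetal may be hydrolysed or C-silylated during isolation.

Fallback, setting out from 7 and returning at 27: the unprotected hydroxy ester 7 is converted with LiN(iPr)2 (2.2 equiv) into the alkoxide–dienolate dianion, which has no leaving group in the β-position. Excess Me3SiCl gives (S)-1-methoxy-2-[3-methyl-1-(trimethylsilyloxy)butyl]-1-(trimethylsilyloxy)buta-1,3-diene F6. Cycloaddition of F6 with 23 under the conditions of step 13 and acid work-up should give benzyl 6-(ArB-oxy)-2-hydroxy-3-[(1S)-1-hydroxy-3-methylbutyl]benzoate F7. Phenol-selective methylation (MeI, K2CO3, acetone) gives benzyl 6-(ArB-oxy)-3-[(1S)-1-hydroxy-3-methylbutyl]-2-methoxybenzoate F8, and silylation of F8 (tBuMe2SiOTf, 2,6-lutidine) gives 27. The free ortho-hydroxybenzylic alcohol of F7 is acid-sensitive, which is why this is not the main route.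

**Step 8.** Mono-benzylation may go to the wrong oxygen or to both, through incomplete dianion formation or proton exchange between mono- and dianion.

Fallback, setting out from 13 and returning at 15: exhaustive benzylation (BnBr, K2CO3, DMF) gives 2,3-bis(benzyloxy)-5-methylbenzaldehyde F9. The benzyl ether ortho to the formyl group is then removed under chelation control with MgBr2·OEt2 (toluene–Et2O, warm), which leaves the 3-benzyl ether and gives 15. Regiocontrol then comes from chelation in a deprotection and not from differential nucleophilicity.

**Step 15.** Hydrogenolysis may over-reduce the benzylic C–O bonds. The ring A carbinol is activated by its ortho-methoxy and para-aryloxy groups, and the acid formed in the step can assist. Alternatively, hydrogen uptake at the crowded benzyl ether may be slow.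

Fallback, setting out from 27 and returning at 28 without hydrogen: BCl3 with pentamethylbenzene as cation scavenger (CH2Cl2, −78 °C) cleaves both benzyl–oxygen bonds by Lewis-acid ionisation, and the benzyl cations are captured by the scavenger. This fallback makes no new compound (F0). The temperature must stay at −78 °C to spare the silyl ethers and the chelated C2 methyl ether.

## Further compounds

F1 | step 13 | benzyl 3-bromoprop-2-ynoate | O=C(OCc1ccccc1)C#CBr
F2 | step 13 | benzyl 6-bromo-3-[(1S)-1-(tert-butyldimethylsilyloxy)-3-methylbutyl]-2-hydroxybenzoate | Oc1c([C@@H](O[Si](C)(C)C(C)(C)C)CC(C)C)ccc(Br)c1C(=O)OCc1ccccc1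
F3 | step 13 | benzyl 6-bromo-3-[(1S)-1-(tert-butyldimethylsilyloxy)-3-methylbutyl]-2-methoxybenzoate | COc1c([C@@H](O[Si](C)(C)C(C)(C)C)CC(C)C)ccc(Br)c1C(=O)OCc1ccccc1
F4 | step 12 | benzyl (E)-3-{2-(benzyloxy)-4-methyl-6-[(triisopropylsilyloxy)methyl]phenoxy}prop-2-enoate | O=C(OCc1ccccc1)/C=C/Oc1c(OCc2ccccc2)cc(C)cc1CO[Si](C(C)C)(C(C)C)C(C)C
F5 | step 12 | benzyl (Z)-2-bromo-3-{2-(benzyloxy)-4-methyl-6-[(triisopropylsilyloxy)methyl]phenoxy}prop-2-enoate | O=C(OCc1ccccc1)/C(Br)=C/Oc1c(OCc2ccccc2)cc(C)cc1CO[Si](C(C)C)(C(C)C)C(C)C
F6 | step 5 | (S)-1-methoxy-2-[3-methyl-1-(trimethylsilyloxy)butyl]-1-(trimethylsilyloxy)buta-1,3-diene | C=CC(=C(OC)O[Si](C)(C)C)[C@@H](O[Si](C)(C)C)CC(C)C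
F7 | step 5 | benzyl 6-{2-(benzyloxy)-4-methyl-6-[(triisopropylsilyloxy)methyl]phenoxy}-2-hydroxy-3-[(1S)-1-hydroxy-3-methylbutyl]benzoate | Oc1c([C@@H](O)CC(C)C)ccc(Oc2c(OCc3ccccc3)cc(C)cc2CO[Si](C(C)C)(C(C)C)C(C)C)c1C(=O)OCc1ccccc1
F8 | step 5 | benzyl 6-{2-(benzyloxy)-4-methyl-6-[(triisopropylsilyloxy)methyl]phenoxy}-3-[(1S)-1-hydroxy-3-methylbutyl]-2-methoxybenzoate | COc1c([C@@H](O)CC(C)C)ccc(Oc2c(OCc3ccccc3)cc(C)cc2CO[Si](C(C)C)(C(C)C)C(C)C)c1C(=O)OCc1ccccc1
F9 | step 8 | 2,3-bis(benzyloxy)-5-methylbenzaldehyde | Cc1cc(C=O)c(OCc2ccccc2)c(OCc2ccccc2)c1
F0 | step 15 | none | none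
A1 | alternative 1 | 6-{2-(benzyloxy)-4-methyl-6-[(triisopropylsilyloxy)methyl]phenoxy}-2-methoxy-3-[(1S)-3-methyl-1-(triisopropylsilyloxy)butyl]benzoic acid | COc1c([C@@H](O[Si](C(C)C)(C(C)C)C(C)C)CC(C)C)ccc(Oc2c(OCc3ccccc3)cc(C)cc2CO[Si](C(C)C)(C(C)C)C(C)C)c1C(=O)O
A2 | alternative 1 | 2-methoxy-3-[(1S)-3-methyl-1-(triisopropylsilyloxy)butyl]-6-(trimethylsilyl)phenyl trifluoromethanesulfonate | COc1c([C@@H](O[Si](C(C)C)(C(C)C)C(C)C)CC(C)C)ccc([Si](C)(C)C)c1OS(=O)(=O)C(F)(F)F
A3 | alternative 1 | carbon dioxide | O=C=O
A4 | alternative 2 | 6-[2-(dimethoxymethyl)-6-hydroxy-4-methylphenoxy]-2-methoxy-3-[(1S)-3-methyl-1-(triisopropylsilyloxy)butyl]benzoic acid | COc1c([C@@H](O[Si](C(C)C)(C(C)C)C(C)C)CC(C)C)ccc(Oc2c(O)cc(C)cc2C(OC)OC)c1C(=O)O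
A5 | alternative 2 | 2-methoxy-3-[(1S)-3-methyl-1-(triisopropylsilyloxy)butyl]-6-(2-oxopent-3-ynyloxy)benzoic acid | COc1c([C@@H](O[Si](C(C)C)(C(C)C)C(C)C)CC(C)C)ccc(OCC(=O)C#CC)c1C(=O)O
A6 | alternative 2 | 1,1-dimethoxypropan-2-one (1,1-dimethoxyacetone) | CC(=O)C(OC)OC
A7 | alternative 3 | methyl 6-{2-(benzyloxy)-4-methyl-6-[(triisopropylsilyloxy)methyl]phenoxy}-2-methoxy-3-[(1S)-3-methyl-1-(triisopropylsilyloxy)butyl]benzoate | COC(=O)c1c(OC)c([C@@H](O[Si](C(C)C)(C(C)C)C(C)C)CC(C)C)ccc1Oc1c(OCc2ccccc2)cc(C)cc1CO[Si](C(C)C)(C(C)C)C(C)C
A8 | alternative 3 | methyl 4-{2-(benzyloxy)-4-methyl-6-[(triisopropylsilyloxy)methyl]phenoxy}-2-oxo-2H-pyran-3-carboxylate | COC(=O)C1=C(Oc2c(OCc3ccccc3)cc(C)cc2CO[Si](C(C)C)(C(C)C)C(C)C)C=COC1=O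
A9 | alternative 3 | (S)-1-methoxy-5-methyl-3-(triisopropylsilyloxy)hex-1-yne | COC#C[C@@H](O[Si](C(C)C)(C(C)C)C(C)C)CC(C)C
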